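C1–C9 are the locants of the 6,8-dioxabicyclo[3.2.2]nonan-7-one core (C1 quaternary bridgehead, C2 carbinol, C5 methyl-bearing bridgehead, O6, C7 lactone carbonyl, O8, C9 ether CH). The enabling feature is that C1 is the α-carbon of the 1,4-dioxan-2-one ring C1–O8–C9–C5–O6–C7 and lies 1,4 across it from C5, so the C2–C3–C4 bridge is a tether on C5 that can be closed onto C1.
Retrosynthesis: after protecting-group and C2 oxidation-level adjustment, cut C1–C2 (lactone enolate onto a C2 Weinreb amide), then the ester C7–O6 and the ether O8–C1. This gives a C5/C9 hydroxy γ-lactone and a racemic α-bromo acid carrying C7, C1 and the acetoxy-alkenyl chain.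
Fragments: the lactone comes from nerol (allylic oxidation, bromide, acetic acid dianion for C3/C2, asymmetric epoxidation, lactonisation); the bromo acid comes from a Still–Gennari olefination and two acid-dianion steps.
Forward order: γ-lactone (temporary holder of O6 and C2), then the O8–C1 ether link, then exchange of the γ-lactone for the dioxanone, then one C1–C2 bond that closes the oxepane and the seven-membered lactone together, then the end-game.
Stereochemistry: C5 and C9 come from one catalyst-controlled epoxidation of the E-olefin with inversion at C5 on lactonisation; C1 is dictated by the C5 tether in the key step; C2 comes from an oxazaborolidine reduction; both Z-olefins come from nerol and the Still–Gennari reaction.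

Key step: step 17

Remark: both enantiomers of the fructose-derived epoxidation ketone and of the methyl oxazaborolidine are taken as commercially available; alkoxides, enolates and carboxylate dianions are treated as forms of the numbered compound they are made from.

Step 1
Reactants: 1 nerol
Product: 2 neryl tert-butyldiphenylsilyl ether
Conditions: tBuPh2SiCl, imidazole, DMF, 0 °C to rt
Reagents that add atoms: tert-butyl(chloro)diphenylsilane, CC(C)(C)[Si](Cl)(c1ccccc1)c1ccccc1
Why: Imidazole-promoted silylation of a primary allylic alcohol is routine, and this silyl ether should survive amide bases, NaH, AlMe3, camphorsulfonic acid and DDQ before fluoride removes it in the last step.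

Step 2
Reactants: 2 neryl tert-butyldiphenylsilyl ether
Product: 3 (2E,6Z)-8-(tert-butyldiphenylsilyloxy)-2,6-dimethylocta-2,6-dien-1-ol
Conditions: SeO2 (0.1 equiv), tBuOOH (3 equiv), salicylic acid (0.1 equiv), CH2Cl2, 0 °C to rt, stopped before over-oxidation
Reagents that add atoms: selenium dioxide, O=[Se]=O (oxygen donor, re-formed by tert-butyl hydroperoxide, CC(C)(C)OO)
Why: Catalytic Riley allylic oxidation (ene reaction, then [2,3]-sigmatropic shift) attacks the more electron-rich terminal olefin at the methyl group trans to the chain, so the E-allylic alcohol should form while the oxygen-deactivated Z-olefin is left alone.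

Step 3
Reactants: 3 (2E,6Z)-8-(tert-butyldiphenylsilyloxy)-2,6-dimethylocta-2,6-dien-1-ol
Product: 4 (2Z,6E)-8-bromo-3,7-dimethylocta-2,6-dien-1-yl tert-butyldiphenylsilyl ether
Conditions: CBr4, PPh3, CH2Cl2, 0 °C; used without chromatography
Reagents that add atoms: carbon tetrabromide, BrC(Br)(Br)Br
Why: Appel bromination converts the primary allylic alcohol into the bromide under neutral conditions, without allylic transposition at this temperature and without touching the silyl ether.

Step 4
Reactants: 4 (2Z,6E)-8-bromo-3,7-dimethylocta-2,6-dien-1-yl tert-butyldiphenylsilyl ether; 5 acetic acid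
Product: 6 (4E,8Z)-10-(tert-butyldiphenylsilyloxy)-4,8-dimethyldeca-4,8-dienoic acid
Conditions: 5 (3 equiv), LiN(iPr)2 (6 equiv), THF/DMPU, 0 to 35 °C; then 4, 0 °C to rt; aq HCl to pH 3
Reagents that add atoms: none
Why: Alkylation of the dilithium dianion of acetic acid at the unhindered primary allylic bromide (carboxylic acid dianion alkylation, SN2) should add C3 and C2 and deliver the free γ,δ-unsaturated acid in one operation.

Step 5
Reactants: 6 (4E,8Z)-10-(tert-butyldiphenylsilyloxy)-4,8-dimethyldeca-4,8-dienoic acid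
Product: 7 3-[(2S,3S)-3-[(3Z)-5-(tert-butyldiphenylsilyloxy)-3-methylpent-3-en-1-yl]-2-methyloxiran-2-yl]propanoic acid
Conditions: 1,2:4,5-di-O-isopropylidene-β-L-erythro-2,3-hexodiulo-2,6-pyranose (L-fructose-derived Shi ketone, 0.3 equiv), KHSO5 (as the triple salt 2KHSO5·KHSO4·K2SO4, 1.2 equiv), K2CO3, Bu4NHSO4 (cat.), MeCN/CH2(OMe)2/aq Na2B4O7 buffer (pH 10.5), 0 °C; NaH2PO4 to pH 5 at 0 °C, crude acid used at once
Reagents that add atoms: potassium peroxymonosulfate, [K+].[O-]S(=O)(=O)OO (oxygen relayed through the dioxirane of the ketone)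
Why: In this Shi asymmetric epoxidation the chiral dioxirane transfers oxygen through a spiro transition state to one face of the E-trisubstituted olefin, the L-fructose-derived ketone giving the (S,S) epoxide (mirror image of the (R,R) sense of the D-fructose catalyst), while the Z-olefin is slowed by its allylic silyloxy group and the bulky silyl ether and the oxidant is kept near one equivalent.

Step 6
Reactants: 7 3-[(2S,3S)-3-[(3Z)-5-(tert-butyldiphenylsilyloxy)-3-methylpent-3-en-1-yl]-2-methyloxiran-2-yl]propanoic acid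
Product: 8 (5R)-5-[(1S,4Z)-6-(tert-butyldiphenylsilyloxy)-1-hydroxy-4-methylhex-4-en-1-yl]-5-methyloxolan-2-one
Conditions: camphorsulfonic acid (0.1 equiv), CH2Cl2, 0 °C to rt
Reagents that add atoms: none
Why: Acid-catalysed 5-exo opening of the epoxide by the carboxyl group occurs at the tertiary carbon C5 with inversion and leaves the C9–O bond intact, which should give the γ-lactone with the (5R) and (9S) configurations of the target.

Step 7
Reactants: 9 3-(tert-butyldimethylsilyloxy)propanal; 10 ethyl 2-[bis(2,2,2-trifluoroethoxy)phosphoryl]propanoate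
Product: 11 ethyl (2Z)-5-(tert-butyldimethylsilyloxy)-2-methylpent-2-enoate
Conditions: KN(SiMe3)2, 18-crown-6, THF, −78 °C
Reagents that add atoms: none
Why: In the Still–Gennari olefination the trifluoroethyl phosphonate adduct eliminates faster than it equilibrates under dissociating conditions, which should give the Z-trisubstituted enoate from an unbranched aliphatic aldehyde.

Step 8
Reactants: 11 ethyl (2Z)-5-(tert-butyldimethylsilyloxy)-2-methylpent-2-enoate
Product: 12 (2Z)-5-(tert-butyldimethylsilyloxy)-2-methylpent-2-en-1-ol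
Conditions: iBu2AlH (2.5 equiv), CH2Cl2, −78 °C; aq potassium sodium tartrate (KNaC4H4O6)
Reagents that add atoms: none
Why: 1,2-Reduction of the enoate by iBu2AlH gives the allylic alcohol without changing the olefin geometry or the silyl ether.

Step 9
Reactants: 12 (2Z)-5-(tert-butyldimethylsilyloxy)-2-methylpent-2-en-1-ol
Product: 13 tert-butyl{[(3Z)-5-(4-methoxybenzyloxy)-4-methylpent-3-en-1-yl]oxy}dimethylsilane
Conditions: NaH, 4-methoxybenzyl chloride, Bu4NI (cat.), THF/DMF, 0 °C to rt
Reagents that add atoms: 4-methoxybenzyl chloride, COc1ccc(CCl)cc1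
Why: Williamson etherification of the primary allylic alkoxide installs a PMB ether that withstands strong bases and the aluminium amide and can later be removed oxidatively beside the silyl ether.

Step 10
Reactants: 13 tert-butyl{[(3Z)-5-(4-methoxybenzyloxy)-4-methylpent-3-en-1-yl]oxy}dimethylsilane
Product: 14 (3Z)-5-(4-methoxybenzyloxy)-4-methylpent-3-en-1-ol
Conditions: Bu4NF, THF, 0 °C to rt; aq NH4Cl
Reagents that add atoms: none
Why: Fluoride cleaves the primary tert-butyldimethylsilyl ether selectively, the PMB ether being inert.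

Step 11
Reactants: 14 (3Z)-5-(4-methoxybenzyloxy)-4-methylpent-3-en-1-ol
Product: 15 1-({[(2Z)-5-iodo-2-methylpent-2-en-1-yl]oxy}methyl)-4-methoxybenzene
Conditions: I2, PPh3, imidazole, CH2Cl2, 0 °C
Reagents that add atoms: iodine, II
Why: Appel-type iodination of the primary alcohol (PPh3/I2/imidazole) proceeds by SN2 displacement of the oxyphosphonium ion under buffered conditions that spare the PMB ether and the Z-olefin.

Step 12
Reactants: 15 1-({[(2Z)-5-iodo-2-methylpent-2-en-1-yl]oxy}methyl)-4-methoxybenzene; 5 acetic acid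
Product: 16 (5Z)-7-(4-methoxybenzyloxy)-6-methylhept-5-enoic acid
Conditions: 5 (3 equiv), LiN(iPr)2 (6 equiv), THF/DMPU, 0 to 35 °C; then 15, 0 °C to rt; aq HCl to pH 3
Reagents that add atoms: none
Why: The acetic acid dianion is alkylated by the primary iodide (carboxylic acid dianion alkylation, SN2), adding the carbons that become C1 and C7, with the low temperature limiting elimination to the diene.

Step 13
Reactants: 16 (5Z)-7-(4-methoxybenzyloxy)-6-methylhept-5-enoic acid
Product: 17 (5Z)-2-bromo-7-(4-methoxybenzyloxy)-6-methylhept-5-enoic acid (racemic)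
Conditions: LiN(iPr)2 (2.2 equiv), THF, −78 to 0 °C; cannulated into CBr4 (1.5 equiv), THF, −78 °C; aq HCl to pH 3
Reagents that add atoms: carbon tetrabromide, BrC(Br)(Br)Br
Why: The dilithium dianion of the acid is brominated at carbon by halogen transfer from CBr4 (α-halogenation of a carboxylic acid dianion), inverse addition keeping the product away from unreacted dianion, and the racemic centre is acceptable because it is planarised in the key step.

Step 14
Reactants: 8 (5R)-5-[(1S,4Z)-6-(tert-butyldiphenylsilyloxy)-1-hydroxy-4-methylhex-4-en-1-yl]-5-methyloxolan-2-one; 17 (5Z)-2-bromo-7-(4-methoxybenzyloxy)-6-methylhept-5-enoic acid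
Product: 18 ether acid joining C9–O8–C1, with the γ-lactone intact (both C1 epimers)
Conditions: NaH (2.7 equiv), 17 (1.5 equiv), THF/DMF, 0 to 40 °C; aq citric acid to pH 4
Reagents that add atoms: none
Why: Williamson etherification of the sodium alkoxide with the sodium α-bromo carboxylate (SN2 at the carbon α to the carboxylate, as in the classical preparation of lactyl ethers from 2-halopropionates) should form the O8–C1 bond, the carboxylate form suppressing enolisation of the electrophile, C9 keeping its configuration because its C–O bond is not broken, and both C1 epimers being usable.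

Step 15
Reactants: 18 ether acid joining C9–O8–C1 (both C1 epimers)
Product: 19 hydroxy acid with free tertiary C5 hydroxyl, C7 acid and C2 N-methoxy-N-methylamide (C1 epimers)
Conditions: AlMe3 (5 equiv), MeNHOMe (5 equiv), CH2Cl2, 0 °C to rt; aq potassium sodium tartrate (KNaC4H4O6), then NaH2PO4 to pH 5; crude used at once
Reagents that add atoms: N,O-dimethylhydroxylamine, CNOC
Why: Weinreb aminolysis of the γ-lactone by the dimethylaluminium amide turns C2 into the amide and frees the tertiary C5 hydroxyl, the C7 acid being masked in the flask as an unreactive aluminium carboxylate.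

Step 16
Reactants: 19 hydroxy acid with free tertiary C5 hydroxyl, C7 acid and C2 N-methoxy-N-methylamide (C1 epimers)
Product: 21 3-alkyl-1,4-dioxan-2-one carrying the Weinreb amide tether on C5 (C1 epimers), via mixed anhydride 20 (not isolated)
Conditions: 2,4,6-trichlorobenzoyl chloride, Et3N, THF, 0 °C; then DMAP, toluene (0.01 M), rt
Reagents that add atoms: none
Why: In this Yamaguchi lactonisation DMAP-mediated acyl transfer from the mixed anhydride to the tertiary hydroxyl closes the six-membered 1,4-dioxan-2-one (6-exo-trig), and under these non-acidic conditions the much less electrophilic amide should not be attacked, so the γ-lactone does not re-form.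

Step 17
Reactants: 21 3-alkyl-1,4-dioxan-2-one carrying the Weinreb amide tether on C5 (C1 epimers)
Product: 23 protected (1R,5R,9S)-6,8-dioxabicyclo[3.2.2]nonane-2,7-dione (PMB ether on the C1 chain; silyl ether on the C9 chain), via tetrahedral lithium alkoxide adduct 22 (not isolated)
Conditions: LiN(SiMe3)2 (1.3 equiv), THF (0.005 M), −78 to −20 °C; AcOH in THF at −78 °C, then pH 7 buffer
Reagents that add atoms: none
Why: The silazide removes the C1–H, which as the α-proton of a lactone is several pK units more acidic than the amide CH2 and is the only proton this weak amide base takes, and the endocyclic tetrasubstituted enolate (on which both C1 epimers of 21 converge) adds to the amide carbonyl C2 held over it by the C4–C3 tether on C5, giving the lithium-chelated adduct 22 that collapses to the ketone only on acidic quench, so the non-enolisable β-keto lactone never meets base and retro-Claisen cleavage is avoided. The closest known reaction type is the intramolecular Claisen (Dieckmann-type) C-acylation of ester and lactone enolates by N-methoxy-N-methylamides, together with the C-alkylation of 1,4-dioxan-2-one (glycolate) enolates to quaternary centres. The single C1–C2 bond closes two rings at once, the oxepane O8–C1–C2–C3–C4–C5–C9 in a 7-(enolexo)-exo-trig mode and the seven-membered lactone ring C1–C2–C3–C4–C5–O6–C7 in a 7-(enolendo)-exo-trig mode, the three-carbon bridge spanning the 1,4-positions of the dioxanone in its boat form. The only new stereocentre, C1, is controlled by the (5R) centre, because the tether reaches only the enolate face syn to itself and the bicycle allows no other configuration, so C1 is formed R. The step needs chemoselective enolisation at C1 and the absence of any other electrophile, which the lactone/amide acidity difference and the choice of ether protecting groups (the acetate comes later) secure, while high dilution suppresses intermolecular condensation.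

Step 18
Reactants: 23 protected (1R,5R,9S)-6,8-dioxabicyclo[3.2.2]nonane-2,7-dione
Product: 24 (1R,5R,9S)-diketone with free allylic alcohol on the C1 chain and silyl ether on the C9 chain
Conditions: DDQ (1.3 equiv), CH2Cl2/pH 7 phosphate buffer, 0 °C
Reagents that add atoms: none
Why: Oxidative cleavage of the electron-rich PMB ether by DDQ (hydride abstraction, then hydrolysis of the oxocarbenium ion) under buffered neutral conditions should spare the silyl ether, the olefins and the base-sensitive β-keto lactone.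

Step 19
Reactants: 24 (1R,5R,9S)-diketone with free allylic alcohol on the C1 chain
Product: 25 (1R,5R,9S)-diketone with allylic acetate on the C1 chain and silyl ether on the C9 chain
Conditions: Ac2O, pyridine, DMAP (cat.), CH2Cl2, 0 °C
Reagents that add atoms: acetic anhydride, CC(=O)OC(C)=O
Why: DMAP-catalysed acetylation of the only free hydroxyl is placed before the ketone reduction so that no hydroxyl differentiation is needed.

Step 20
Reactants: 25 (1R,5R,9S)-diketone with allylic acetate on the C1 chain
Product: 26 (1R,2S,5R,9S)-2-hydroxy lactone with allylic acetate on the C1 chain and silyl ether on the C9 chain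
Conditions: (R)-2-methyl-CBS-oxazaborolidine [(3aR)-1-methyl-3,3-diphenyltetrahydro-1H,3H-pyrrolo[1,2-c][1,3,2]oxazaborole] (1.0 equiv), catecholborane (2 equiv), toluene/CH2Cl2, −78 to −40 °C; pH 7 buffer
Reagents that add atoms: none
Why: In this Corey–Bakshi–Shibata reduction the (R)-oxazaborolidine binds the C2 carbonyl anti to its larger flank (quaternary C1) and delivers hydride to the face that gives the (2S) alcohol, reagent control being used because the two faces of the bridge ketone are similar, and catecholborane is chosen because it should neither hydroborate the trisubstituted olefins nor reduce the esters at this temperature.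

Step 21
Reactants: 26 (1R,2S,5R,9S)-2-hydroxy lactone with allylic acetate on the C1 chain and silyl ether on the C9 chain
Product: 27 target CNP0174851.1
Conditions: HF·pyridine, pyridine, THF, 0 °C to rt
Reagents that add atoms: none
Why: Fluoride cleavage of the primary allylic silyl ether under buffered, non-basic conditions should leave the acetate and the lactone intact and avoid retro-aldol opening of the β-hydroxy lactone.

Compound list
1 | nerol, (2Z)-3,7-dimethylocta-2,6-dien-1-ol | CC(C)=CCC/C(C)=C\CO | starting material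
2 | tert-butyl{[(2Z)-3,7-dimethylocta-2,6-dien-1-yl]oxy}diphenylsilane | CC(C)=CCC/C(C)=C\CO[Si](c1ccccc1)(c1ccccc1)C(C)(C)C | intermediate
3 | (2E,6Z)-8-(tert-butyldiphenylsilyloxy)-2,6-dimethylocta-2,6-dien-1-ol | OC/C(C)=C/CC/C(C)=C\CO[Si](c1ccccc1)(c1ccccc1)C(C)(C)C | intermediate
4 | (2Z,6E)-8-bromo-3,7-dimethylocta-2,6-dien-1-yl tert-butyldiphenylsilyl ether | BrC/C(C)=C/CC/C(C)=C\CO[Si](c1ccccc1)(c1ccccc1)C(C)(C)C | intermediate
5 | acetic acid | CC(=O)O | starting material
6 | (4E,8Z)-10-(tert-butyldiphenylsilyloxy)-4,8-dimethyldeca-4,8-dienoic acid | OC(=O)CC/C(C)=C/CC/C(C)=C\CO[Si](c1ccccc1)(c1ccccc1)C(C)(C)C | intermediate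
7 | 3-[(2S,3S)-3-[(3Z)-5-(tert-butyldiphenylsilyloxy)-3-methylpent-3-en-1-yl]-2-methyloxiran-2-yl]propanoic acid | OC(=O)CC[C@]1(C)O[C@H]1CC/C(C)=C\CO[Si](c2ccccc2)(c2ccccc2)C(C)(C)C | intermediate
8 | (5R)-5-[(1S,4Z)-6-(tert-butyldiphenylsilyloxy)-1-hydroxy-4-methylhex-4-en-1-yl]-5-methyloxolan-2-one | O=C1CC[C@@](C)(O1)[C@@H](O)CC/C(C)=C\CO[Si](c2ccccc2)(c2ccccc2)C(C)(C)C | intermediate
9 | 3-(tert-butyldimethylsilyloxy)propanal | O=CCCO[Si](C)(C)C(C)(C)C | starting material
10 | ethyl 2-[bis(2,2,2-trifluoroethoxy)phosphoryl]propanoate | CCOC(=O)C(C)P(=O)(OCC(F)(F)F)OCC(F)(F)F | starting material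
11 | ethyl (2Z)-5-(tert-butyldimethylsilyloxy)-2-methylpent-2-enoate | CCOC(=O)/C(C)=C\CCO[Si](C)(C)C(C)(C)C | intermediate
12 | (2Z)-5-(tert-butyldimethylsilyloxy)-2-methylpent-2-en-1-ol | OC/C(C)=C\CCO[Si](C)(C)C(C)(C)C | intermediate
13 | tert-butyl{[(3Z)-5-(4-methoxybenzyloxy)-4-methylpent-3-en-1-yl]oxy}dimethylsilane | COc1ccc(COC/C(C)=C\CCO[Si](C)(C)C(C)(C)C)cc1 | intermediate
14 | (3Z)-5-(4-methoxybenzyloxy)-4-methylpent-3-en-1-ol | COc1ccc(COC/C(C)=C\CCO)cc1 | intermediate
15 | 1-({[(2Z)-5-iodo-2-methylpent-2-en-1-yl]oxy}methyl)-4-methoxybenzene | COc1ccc(COC/C(C)=C\CCI)cc1 | intermediate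
16 | (5Z)-7-(4-methoxybenzyloxy)-6-methylhept-5-enoic acid | COc1ccc(COC/C(C)=C\CCCC(=O)O)cc1 | intermediate
17 | (5Z)-2-bromo-7-(4-methoxybenzyloxy)-6-methylhept-5-enoic acid, racemic | COc1ccc(COC/C(C)=C\CCC(Br)C(=O)O)cc1 | intermediate
18 | (5Z)-2-{[(1S,4Z)-6-(tert-butyldiphenylsilyloxy)-4-methyl-1-[(2R)-2-methyl-5-oxooxolan-2-yl]hex-4-en-1-yl]oxy}-7-(4-methoxybenzyloxy)-6-methylhept-5-enoic acid, both epimers at the ether-bearing α-carbon (C1) | O=C1CC[C@@](C)(O1)[C@@H](OC(CC/C=C(/C)COCc2ccc(OC)cc2)C(=O)O)CC/C(C)=C\CO[Si](c3ccccc3)(c3ccccc3)C(C)(C)C | intermediate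
19 | (5Z)-2-{[(4R,5S,8Z)-10-(tert-butyldiphenylsilyloxy)-4-hydroxy-1-[methoxy(methyl)amino]-4,8-dimethyl-1-oxodec-8-en-5-yl]oxy}-7-(4-methoxybenzyloxy)-6-methylhept-5-enoic acid, both C1 epimers | CON(C)C(=O)CC[C@@](C)(O)[C@@H](OC(CC/C=C(/C)COCc1ccc(OC)cc1)C(=O)O)CC/C(C)=C\CO[Si](c1ccccc1)(c1ccccc1)C(C)(C)C | intermediate
20 | mixed anhydride of 19 (C7 carboxyl) with 2,4,6-trichlorobenzoic acid | CON(C)C(=O)CC[C@@](C)(O)[C@@H](OC(CC/C=C(/C)COCc1ccc(OC)cc1)C(=O)OC(=O)c1c(Cl)cc(Cl)cc1Cl)CC/C(C)=C\CO[Si](c1ccccc1)(c1ccccc1)C(C)(C)C | intermediate (not isolated)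
21 | 3-[(2R,3S)-3-[(3Z)-5-(tert-butyldiphenylsilyloxy)-3-methylpent-3-en-1-yl]-5-[(3Z)-5-(4-methoxybenzyloxy)-4-methylpent-3-en-1-yl]-2-methyl-6-oxo-1,4-dioxan-2-yl]-N-methoxy-N-methylpropanamide, both epimers at dioxanone C5 (core C1) | CON(C)C(=O)CC[C@@]1(C)OC(=O)C(CC/C=C(/C)COCc2ccc(OC)cc2)O[C@H]1CC/C(C)=C\CO[Si](c3ccccc3)(c3ccccc3)C(C)(C)C | intermediate
22 | lithium (1R,5R,9S)-9-[(3Z)-5-(tert-butyldiphenylsilyloxy)-3-methylpent-3-en-1-yl]-2-[methoxy(methyl)amino]-1-[(3Z)-5-(4-methoxybenzyloxy)-4-methylpent-3-en-1-yl]-5-methyl-7-oxo-6,8-dioxabicyclo[3.2.2]nonan-2-olate | COc1ccc(COC/C(C)=C\CC[C@@]23O[C@@H](CC/C(C)=C\CO[Si](c4ccccc4)(c4ccccc4)C(C)(C)C)[C@@](C)(CCC2([O-])N(C)OC)OC3=O)cc1.[Li+] | intermediate (not isolated)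
23 | (1R,5R,9S)-9-[(3Z)-5-(tert-butyldiphenylsilyloxy)-3-methylpent-3-en-1-yl]-1-[(3Z)-5-(4-methoxybenzyloxy)-4-methylpent-3-en-1-yl]-5-methyl-6,8-dioxabicyclo[3.2.2]nonane-2,7-dione | COc1ccc(COC/C(C)=C\CC[C@@]23O[C@@H](CC/C(C)=C\CO[Si](c4ccccc4)(c4ccccc4)C(C)(C)C)[C@@](C)(CCC2=O)OC3=O)cc1 | intermediate
24 | (1R,5R,9S)-9-[(3Z)-5-(tert-butyldiphenylsilyloxy)-3-methylpent-3-en-1-yl]-1-[(3Z)-5-hydroxy-4-methylpent-3-en-1-yl]-5-methyl-6,8-dioxabicyclo[3.2.2]nonane-2,7-dione | OC/C(C)=C\CC[C@@]12O[C@@H](CC/C(C)=C\CO[Si](c3ccccc3)(c3ccccc3)C(C)(C)C)[C@@](C)(CCC1=O)OC2=O | intermediate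
25 | (2Z)-5-[(1R,5R,9S)-9-[(3Z)-5-(tert-butyldiphenylsilyloxy)-3-methylpent-3-en-1-yl]-5-methyl-2,7-dioxo-6,8-dioxabicyclo[3.2.2]nonan-1-yl]-2-methylpent-2-en-1-yl acetate | CC(=O)OC/C(C)=C\CC[C@@]12O[C@@H](CC/C(C)=C\CO[Si](c3ccccc3)(c3ccccc3)C(C)(C)C)[C@@](C)(CCC1=O)OC2=O | intermediate
26 | (2Z)-5-[(1R,2S,5R,9S)-9-[(3Z)-5-(tert-butyldiphenylsilyloxy)-3-methylpent-3-en-1-yl]-2-hydroxy-5-methyl-7-oxo-6,8-dioxabicyclo[3.2.2]nonan-1-yl]-2-methylpent-2-en-1-yl acetate | CC(=O)OC/C(C)=C\CC[C@@]12O[C@@H](CC/C(C)=C\CO[Si](c3ccccc3)(c3ccccc3)C(C)(C)C)[C@@](C)(CC[C@@H]1O)OC2=O | intermediate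
27 | (2Z)-5-[(1R,2S,5R,9S)-2-hydroxy-9-[(3Z)-5-hydroxy-3-methylpent-3-en-1-yl]-5-methyl-7-oxo-6,8-dioxabicyclo[3.2.2]nonan-1-yl]-2-methylpent-2-en-1-yl acetate (CNP0174851.1) | CC(=O)OC/C(C)=C\CC[C@@]12O[C@@H](CC/C(C)=C\CO)[C@@](C)(CC[C@@H]1O)OC2=O | target

Total step count: 21. Longest linear sequence: 15 steps (steps 7 to 13, then 14 to 21); the nerol branch takes 14.

Steps most likely to fail

Step 17. The enolate may not reach the amide carbonyl at a useful rate, because the dioxanone has to adopt a boat with the tether axial. Intermolecular Claisen condensation, base-induced breakdown of the N-methoxy amide, or retro-Claisen opening of the β-keto lactone during quench could then take over. The fallback forms the same C1–C2 bond and the same two rings by an aldol addition instead of an acylation and sets out from 21. KN(SiMe3)2 is added at −78 °C to 21 premixed with tBuMe2SiCl, trapping the enolate as the tert-butyldimethylsilyl ketene acetal F1. iBu2AlH at −78 °C then reduces the Weinreb amide to the aldehyde F2 while the lactone is masked. BF3·OEt2 in CH2Cl2 at −78 °C triggers an intramolecular Mukaiyama aldol addition to the bicyclic β-hydroxy lactone F3 (C2 epimers, C1 again fixed by the tether). Dess–Martin periodinane oxidation returns to 23.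

Step 14. Displacement at the secondary α-bromo carboxylate by a hindered alkoxide may be slow, so that loss of HBr from 17 and alkoxide-induced migration of the lactone acyl group (γ- to δ-lactone) compete. The fallback uses a far stronger electrophile at low temperature and sets out from 16 and 8. Allyl bromide/K2CO3 converts 16 into the allyl ester F4. Enolate hydroxylation with KN(SiMe3)2 and 2-(phenylsulfonyl)-3-phenyloxaziridine gives the α-hydroxy ester F5, and Tf2O/2,6-lutidine gives the α-triflyloxy ester F6. The sodium alkoxide of 8 (NaN(SiMe3)2, THF, −40 °C) is alkylated by F6 to the ether allyl ester F7, and Pd(PPh3)4/morpholine removes the allyl group to return to 18.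

Step 5. The dioxirane may also epoxidise the second trisubstituted olefin, since an allylic silyl ether deactivates it only moderately, and the carboxylate substrate may erode facial control. The fallback uses a hydroxyl-directed epoxidation before chain extension and sets out from 3. Sharpless asymmetric epoxidation (Ti(OiPr)4, L-(+)-diethyl tartrate, tBuOOH, 4 Å molecular sieves, −20 °C), which can engage only the allylic alcohol olefin, gives the (2S,3S)-epoxy alcohol F8. Dess–Martin oxidation gives the epoxy aldehyde F9, which has no α-hydrogen and so cannot epimerise. Wittig reaction with Ph3P=CHCO2Et gives the epoxy enoate F10, and diimide (2-nitrobenzenesulfonylhydrazide, Et3N) saturates only the disubstituted conjugated olefin to the epoxy ester F11. LiOH saponification returns to 7, so 4 and 6 are not made on this path.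

Further compounds
F1 | step 17 | tert-butyldimethylsilyl ketene acetal of 21 (2-silyloxy-5,6-dihydro-1,4-dioxine carrying the Weinreb amide tether) | CON(C)C(=O)CC[C@@]1(C)OC(O[Si](C)(C)C(C)(C)C)=C(CC/C=C(/C)COCc2ccc(OC)cc2)O[C@H]1CC/C(C)=C\CO[Si](c3ccccc3)(c3ccccc3)C(C)(C)C
F2 | step 17 | aldehyde from reduction of the amide of F1 (C2 aldehyde, ketene acetal intact) | O=CCC[C@@]1(C)OC(O[Si](C)(C)C(C)(C)C)=C(CC/C=C(/C)COCc2ccc(OC)cc2)O[C@H]1CC/C(C)=C\CO[Si](c3ccccc3)(c3ccccc3)C(C)(C)C
F3 | step 17 | (1R,5R,9S)-2-hydroxy-6,8-dioxabicyclo[3.2.2]nonan-7-one with PMB and silyl ethers, C2 epimers | COc1ccc(COC/C(C)=C\CC[C@@]23O[C@@H](CC/C(C)=C\CO[Si](c4ccccc4)(c4ccccc4)C(C)(C)C)[C@@](C)(CCC2O)OC3=O)cc1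
F4 | step 14 | allyl (5Z)-7-(4-methoxybenzyloxy)-6-methylhept-5-enoate | COc1ccc(COC/C(C)=C\CCCC(=O)OCC=C)cc1
F5 | step 14 | allyl (5Z)-2-hydroxy-7-(4-methoxybenzyloxy)-6-methylhept-5-enoate, racemic | COc1ccc(COC/C(C)=C\CCC(O)C(=O)OCC=C)cc1
F6 | step 14 | allyl (5Z)-7-(4-methoxybenzyloxy)-6-methyl-2-(trifluoromethylsulfonyloxy)hept-5-enoate, racemic | COc1ccc(COC/C(C)=C\CCC(OS(=O)(=O)C(F)(F)F)C(=O)OCC=C)cc1
F7 | step 14 | allyl ester of 18, both C1 epimers | O=C1CC[C@@](C)(O1)[C@@H](OC(CC/C=C(/C)COCc2ccc(OC)cc2)C(=O)OCC=C)CC/C(C)=C\CO[Si](c3ccccc3)(c3ccccc3)C(C)(C)C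
F8 | step 5 | [(2S,3S)-3-[(3Z)-5-(tert-butyldiphenylsilyloxy)-3-methylpent-3-en-1-yl]-2-methyloxiran-2-yl]methanol | OC[C@]1(C)O[C@H]1CC/C(C)=C\CO[Si](c2ccccc2)(c2ccccc2)C(C)(C)C
F9 | step 5 | (2R,3S)-3-[(3Z)-5-(tert-butyldiphenylsilyloxy)-3-methylpent-3-en-1-yl]-2-methyloxirane-2-carbaldehyde | O=C[C@]1(C)O[C@H]1CC/C(C)=C\CO[Si](c2ccccc2)(c2ccccc2)C(C)(C)C
F10 | step 5 | ethyl (2E)-3-[(2S,3S)-3-[(3Z)-5-(tert-butyldiphenylsilyloxy)-3-methylpent-3-en-1-yl]-2-methyloxiran-2-yl]prop-2-enoate | CCOC(=O)/C=C/[C@]1(C)O[C@H]1CC/C(C)=C\CO[Si](c2ccccc2)(c2ccccc2)C(C)(C)C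
F11 | step 5 | ethyl 3-[(2S,3S)-3-[(3Z)-5-(tert-butyldiphenylsilyloxy)-3-methylpent-3-en-1-yl]-2-methyloxiran-2-yl]propanoate | CCOC(=O)CC[C@]1(C)O[C@H]1CC/C(C)=C\CO[Si](c2ccccc2)(c2ccccc2)C(C)(C)C
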